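The numbers of this flask are made up; no experiment stands behind them.

I started from 7.8, the equilibrium constant between electrophile and dormant form, since what sits in the dormant form already counts as reacted.

- summer: electrophile 0.20 M; nucleophile 3.00 equiv; free base 2.00 equiv; time 5.0 d
- spring: electrophile 0.20 M; nucleophile 3.00 equiv; free base 4.00 equiv; time 5.0 d

- part of the electrophile that has reacted at the end, summer
- part of the electrophile that has reacted at the end, spring
- what raising the equivalents of free base from its lowest to its highest value here does to the part of the electrophile that has reacted (changes below 5 percentage points count as none) (it rises / no change / it falls)

- what has gone from electrophile into another species counts as reacted, even if it can come back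
- run time (summer): 5.0 d

    acid set free + free base ⇌ salt of the base (K1 = 2600 /M, k1 = 4.7 /M/h)
    nucleophile + acid set free ⇌ protonated nucleophile, settled at all times (K2 = 620 /M)
    electrophile + nucleophile ⇌ acid set free + target (K3 = 0.11, k3 = 0.072 /M/h)
    free base + target → over-reaction product (k4 = 0.089 /M/h)
    electrophile ⇌ dormant form (K5 = 7.8, k5 = 0.98 /h)

The forward step to the dormant form has a half-life of 0.71 h, much shorter than the run of 5.0 d, so I treated the two forms as one pool at balance. That gave 11.4% for the fraction of the pool standing as electrophile, the free share. So 88.6% of the charge counted as reacted within hours, and I had only the correction left to compute.

But the pool leaks, because the nucleophile takes the free share. With the nucleophile taken as charged, this is a pseudo-first-order loss of 0.118 /d from the pool. I dropped the way back, because at balance with the nucleophile as charged, acid set free stood to protonated nucleophile as one to 370, so little of it stayed free to return. The fraction of the pool left was then 55.5%, and the reacted part 93.7%. Free base entered neither factor, so I committed to that figure for summer and spring, with no change.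

The forecast gave 93.2% for summer and 93.6% for spring, with the trend no change, holding that “the slow forward reaction through the small free fraction only adds a few more points”. My figure stood 0.5 percentage points above its summer number and 0.100 points above its spring number.

The simulation gave 93.4% for summer and 93.5% for spring, with the trend no change, a change of 0.05 points.

In summer the dormant form filled first, the turnover of that step reaching its midpoint by 0.323 h. Over the following days the nucleophile drew on the electrophile, that step's midpoint falling at 1.84 d, while free base carried target on to over-reaction product, which stood at 32.1% at 5.00 d. The free share of the summer pool at that time gives 6.75% electrophile, against 6.6% in the flask. In the neighbour charged with 0.80 M of electrophile, it gives 2.39%, against 2.2% in the flask.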